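The target is an (R)-carvone-derived bisabolane: a cis-epoxy cyclohexanone carrying a trans isovalerate and a cross-conjugated dienone side chain that ends in a tertiary allylic hydroperoxide.

**Strategy.** Everything rests on cutting the cross-conjugated dienone between its ketone carbon and the (E)-alkene CH next to it. That ketone carbon sits between two sp2 carbons: the methylene-bearing carbon on C4 of the 7-oxabicyclo[4.1.0]heptan-2-one ring and the vinyl CH of the hydroperoxy-bearing chain. A Stille acylation therefore joins an acryloyl chloride that carries the complete epoxy-ketone ring, with all four stereocentres and the isovalerate, to an (E)-vinylstannane whose tertiary hydroperoxide is masked as a perketal. One operation gives the divinyl ketone at the final oxidation level with the alkene geometry retained; only a mild acidic unmasking follows. The ring stereocentres are relayed from C5 of (R)-carvone.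

Key step: step 11

Remark: the hydroperoxide is carried through the coupling as its 2-methoxyprop-2-yl perketal; the small peroxides 13 and 14 are to be handled cold, in solution and behind a shield.

**Step 1**
Reactants: 1 (R)-(−)-carvone; 2 3-methylbutanoic acid
Product: 3 (1S,6S)-3-methyl-2-oxo-6-(prop-1-en-2-yl)cyclohex-3-en-1-yl 3-methylbutanoate (ester trans to the isopropenyl group)
Conditions: Mn(OAc)3·2H2O (3 equiv), 2 (10 equiv), benzene, reflux, Dean–Stark
Reagents that add atoms: none
Why: Mn(III)-mediated α'-acyloxylation of an enone, in which carboxylate exchange on manganese and ligand transfer to the C6 manganese enolate should place the acyloxy group anti to the neighbouring C5 isopropenyl group, which is also the more stable trans-diequatorial arrangement.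

**Step 2**
Reactants: 3
Product: 4 (1S,6S)-6-(3-chloroprop-1-en-2-yl)-3-methyl-2-oxocyclohex-3-en-1-yl 3-methylbutanoate
Conditions: Ca(OCl)2, solid CO2, CH2Cl2/H2O, 0 °C
Reagents that add atoms: calcium hypochlorite, [Ca+2].[O-]Cl.[O-]Cl
Why: Ene-type allylic chlorination by HOCl made in situ should attack only the electron-rich 1,1-disubstituted alkene and lose a methyl proton to give the 2-(chloromethyl)vinyl group, while the conjugated ring alkene stays inert and no stereocentre is touched.

**Step 3**
Reactants: 4
Product: 5 (1S,2S,6S)-6-(3-chloroprop-1-en-2-yl)-2-hydroxy-3-methylcyclohex-3-en-1-yl 3-methylbutanoate (OH cis to the C6 side chain, trans to the ester)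
Conditions: NaBH4, CeCl3·7H2O, MeOH, −78 °C
Reagents that add atoms: none
Why: Luche 1,2-reduction with axial hydride delivery to the half-chair that holds both ring substituents equatorial should give the equatorial carbinol, cis to the side chain as in carvone to cis-carveol, and the low temperature should spare the ester and allylic chloride and suppress acyl migration.

**Step 4**
Reactants: 5
Product: 6 (1R,2R,3S,4S,6S)-4-(3-chloroprop-1-en-2-yl)-2-hydroxy-1-methyl-7-oxabicyclo[4.1.0]heptan-3-yl 3-methylbutanoate (epoxide cis to OH and to the side chain)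
Conditions: VO(acac)2 (5 mol %), t-BuOOH (1.2 equiv), CH2Cl2, 0 °C
Reagents that add atoms: tert-butyl hydroperoxide, CC(C)(C)OO
Why: Vanadium-catalysed hydroxyl-directed epoxidation should deliver oxygen to the ring alkene from the face of the allylic alcohol, setting both epoxide carbons cis to the OH and hence cis to the side chain, and should leave the undirected chloromethyl-vinyl alkene alone.

**Step 5**
Reactants: 6
Product: 7 (1S,3S,4S,6S)-4-(3-chloroprop-1-en-2-yl)-1-methyl-2-oxo-7-oxabicyclo[4.1.0]heptan-3-yl 3-methylbutanoate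
Conditions: Dess–Martin periodinane, CH2Cl2, 0 °C to rt
Reagents that add atoms: none
Why: Dess–Martin oxidation of the secondary alcohol under near-neutral conditions should give the epoxy ketone without opening the epoxide or epimerising the acyloxy-bearing carbon.

**Step 6**
Reactants: 7
Product: 10 (1S,3S,4S,6S)-1-methyl-2-oxo-4-(3-oxoprop-1-en-2-yl)-7-oxabicyclo[4.1.0]heptan-3-yl 3-methylbutanoate, via allylic iodide 8 (not isolated), via N-alkoxymorpholinium iodide 9 (not isolated)
Conditions: NMO (4 equiv), NaI (0.2 equiv), 4 Å MS, MeCN, 40 °C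
Reagents that add atoms: 4-methylmorpholine N-oxide, C[N+]1([O-])CCOCC1; sodium iodide, [Na+].[I-] (iodine only in 8 and 9)
Why: Ganem-type N-oxide oxidation of an allylic halide (Finkelstein activation, O-alkylation of the N-oxide, then loss of N-methylmorpholine) should give the 2-substituted acrolein under weakly basic conditions that the ester and epoxy ketone tolerate.

**Step 7**
Reactants: 10
Product: 11 2-[(1S,3S,4S,6S)-6-methyl-4-(3-methylbutanoyloxy)-5-oxo-7-oxabicyclo[4.1.0]heptan-3-yl]prop-2-enoic acid
Conditions: NaClO2, NaH2PO4, 2-methylbut-2-ene, t-BuOH/H2O, 0 °C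
Reagents that add atoms: sodium chlorite, [Na+].[O-]Cl=O
Why: Pinnick oxidation should convert the enal into the acrylic acid at buffered pH, with the alkene scavenger removing HOCl before it can reach the methylene group or the epoxide.

**Step 8**
Reactants: 12 2-methylbut-3-yn-2-ol
Product: 13 3-hydroperoxy-3-methylbut-1-yne
Conditions: 50% aq. H2O2, H2SO4, 0 °C to rt
Reagents that add atoms: hydrogen peroxide, OO
Why: Acid-catalysed SN1 perhydrolysis of a tertiary propargylic alcohol should exchange OH for OOH at the only carbon that can ionise.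

**Step 9**
Reactants: 13
Product: 14 3-[(2-methoxypropan-2-yl)peroxy]-3-methylbut-1-yne
Conditions: 2-methoxypropene, PPTS (cat.), CH2Cl2, 0 °C
Reagents that add atoms: 2-methoxypropene, C=C(C)OC
Why: Acid-catalysed addition of the hydroperoxide to the enol ether (perketal formation) should mask the acidic, easily reduced OOH as a dialkyl peroxide that survives organometallic steps.

**Step 10**
Reactants: 14
Product: 15 tributyl{(1E)-3-[(2-methoxypropan-2-yl)peroxy]-3-methylbut-1-en-1-yl}stannane
Conditions: Bu3SnH (1.1 equiv), PdCl2(PPh3)2 (2 mol %), THF, 0 °C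
Reagents that add atoms: tributyltin hydride, CCCC[SnH](CCCC)CCCC
Why: Palladium-catalysed syn-hydrostannation of a terminal alkyne should fix the E geometry and, because of the quaternary propargylic carbon, place tin on the terminal carbon, and the fast catalysed addition at 0 °C should outrun reduction of the dialkyl peroxide.

**Step 11**
Reactants: 11; 15
Product: 17 (1S,3S,4S,6S)-4-{(4E)-6-[(2-methoxypropan-2-yl)peroxy]-6-methyl-3-oxohepta-1,4-dien-2-yl}-1-methyl-2-oxo-7-oxabicyclo[4.1.0]heptan-3-yl 3-methylbutanoate, via acid chloride 16 (not isolated)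
Conditions: 1-chloro-N,N,2-trimethylprop-1-en-1-amine, CH2Cl2, 0 °C to rt; then 15, Pd2(dba)3 (2.5 mol %), AsPh3 (10 mol %), THF, 40 °C
Reagents that add atoms: 1-chloro-N,N,2-trimethylprop-1-en-1-amine (Ghosez reagent), CC(C)=C(Cl)N(C)C (chlorine only in 16)
Why: The Ghosez reagent should turn acid 11 into acyl chloride 16 without releasing HCl; Pd(0) then inserts into the acyl–Cl bond, the (E)-alkenyl group of 15 moves from tin to the acyl-palladium(II) with retention, and reductive elimination forms the ketone-carbon to vinyl-CH bond (Migita–Kosugi–Stille ketone synthesis from an acid chloride and a vinylstannane). No ring is closed and no stereocentre is created: the E geometry is carried over from step 10 and the four ring stereocentres are spectators. The step needs oxidative addition at the acyl chloride in preference to the O–O bond, the epoxy ketone and the ester, which the fast acyl–Cl insertion, the phosphine-free arsine ligand and the mild temperature should secure. It also needs alkenyl rather than butyl transfer, which the sp2 group on tin provides, and no decarbonylation, which rapid transmetalation at 40 °C should prevent. The absence of base protects the epimerisable acyloxy-bearing carbon and both enone acceptors, and the perketal keeps a free OOH away from the catalyst.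

**Step 12**
Reactants: 17
Product: 18 (1S,3S,4S,6S)-4-[(4E)-6-hydroperoxy-6-methyl-3-oxohepta-1,4-dien-2-yl]-1-methyl-2-oxo-7-oxabicyclo[4.1.0]heptan-3-yl 3-methylbutanoate (CNP0241468.1)
Conditions: AcOH/THF/H2O (4:2:1), rt
Reagents that add atoms: none
Why: Mild acid hydrolysis of the perketal should release the hydroperoxide, acetone and methanol under conditions too weak to open the epoxide, cleave the ester or trigger base-type peroxide addition to the enones.

**Compound list**

1 | (R)-(−)-carvone, (5R)-2-methyl-5-(prop-1-en-2-yl)cyclohex-2-en-1-one | C=C(C)[C@@H]1CC=C(C)C(=O)C1 | starting material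
2 | 3-methylbutanoic acid (isovaleric acid) | CC(C)CC(=O)O | starting material
3 | (1S,6S)-3-methyl-2-oxo-6-(prop-1-en-2-yl)cyclohex-3-en-1-yl 3-methylbutanoate | C=C(C)[C@@H]1CC=C(C)C(=O)[C@H]1OC(=O)CC(C)C | intermediate
4 | (1S,6S)-6-(3-chloroprop-1-en-2-yl)-3-methyl-2-oxocyclohex-3-en-1-yl 3-methylbutanoate | C=C(CCl)[C@@H]1CC=C(C)C(=O)[C@H]1OC(=O)CC(C)C | intermediate
5 | (1S,2S,6S)-6-(3-chloroprop-1-en-2-yl)-2-hydroxy-3-methylcyclohex-3-en-1-yl 3-methylbutanoate | C=C(CCl)[C@@H]1CC=C(C)[C@H](O)[C@H]1OC(=O)CC(C)C | intermediate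
6 | (1R,2R,3S,4S,6S)-4-(3-chloroprop-1-en-2-yl)-2-hydroxy-1-methyl-7-oxabicyclo[4.1.0]heptan-3-yl 3-methylbutanoate | C=C(CCl)[C@@H]1C[C@@H]2O[C@]2(C)[C@H](O)[C@H]1OC(=O)CC(C)C | intermediate
7 | (1S,3S,4S,6S)-4-(3-chloroprop-1-en-2-yl)-1-methyl-2-oxo-7-oxabicyclo[4.1.0]heptan-3-yl 3-methylbutanoate | C=C(CCl)[C@@H]1C[C@@H]2O[C@]2(C)C(=O)[C@H]1OC(=O)CC(C)C | intermediate
8 | (1S,3S,4S,6S)-4-(3-iodoprop-1-en-2-yl)-1-methyl-2-oxo-7-oxabicyclo[4.1.0]heptan-3-yl 3-methylbutanoate (not isolated) | C=C(CI)[C@@H]1C[C@@H]2O[C@]2(C)C(=O)[C@H]1OC(=O)CC(C)C | intermediate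
9 | 4-methyl-4-({2-[(1S,3S,4S,6S)-6-methyl-4-(3-methylbutanoyloxy)-5-oxo-7-oxabicyclo[4.1.0]heptan-3-yl]prop-2-en-1-yl}oxy)morpholin-4-ium iodide (not isolated) | C=C(CO[N+]3(C)CCOCC3)[C@@H]1C[C@@H]2O[C@]2(C)C(=O)[C@H]1OC(=O)CC(C)C.[I-] | intermediate
10 | (1S,3S,4S,6S)-1-methyl-2-oxo-4-(3-oxoprop-1-en-2-yl)-7-oxabicyclo[4.1.0]heptan-3-yl 3-methylbutanoate | C=C(C=O)[C@@H]1C[C@@H]2O[C@]2(C)C(=O)[C@H]1OC(=O)CC(C)C | intermediate
11 | 2-[(1S,3S,4S,6S)-6-methyl-4-(3-methylbutanoyloxy)-5-oxo-7-oxabicyclo[4.1.0]heptan-3-yl]prop-2-enoic acid | C=C(C(=O)O)[C@@H]1C[C@@H]2O[C@]2(C)C(=O)[C@H]1OC(=O)CC(C)C | intermediate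
12 | 2-methylbut-3-yn-2-ol | C#CC(C)(C)O | starting material
13 | 3-hydroperoxy-3-methylbut-1-yne | C#CC(C)(C)OO | intermediate
14 | 3-[(2-methoxypropan-2-yl)peroxy]-3-methylbut-1-yne | C#CC(C)(C)OOC(C)(C)OC | intermediate
15 | tributyl{(1E)-3-[(2-methoxypropan-2-yl)peroxy]-3-methylbut-1-en-1-yl}stannane | CCCC[Sn](CCCC)(CCCC)/C=C/C(C)(C)OOC(C)(C)OC | intermediate
16 | 2-[(1S,3S,4S,6S)-6-methyl-4-(3-methylbutanoyloxy)-5-oxo-7-oxabicyclo[4.1.0]heptan-3-yl]prop-2-enoyl chloride (not isolated) | C=C(C(=O)Cl)[C@@H]1C[C@@H]2O[C@]2(C)C(=O)[C@H]1OC(=O)CC(C)C | intermediate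
17 | (1S,3S,4S,6S)-4-{(4E)-6-[(2-methoxypropan-2-yl)peroxy]-6-methyl-3-oxohepta-1,4-dien-2-yl}-1-methyl-2-oxo-7-oxabicyclo[4.1.0]heptan-3-yl 3-methylbutanoate | C=C(C(=O)/C=C/C(C)(C)OOC(C)(C)OC)[C@@H]1C[C@@H]2O[C@]2(C)C(=O)[C@H]1OC(=O)CC(C)C | intermediate
18 | (1S,3S,4S,6S)-4-[(4E)-6-hydroperoxy-6-methyl-3-oxohepta-1,4-dien-2-yl]-1-methyl-2-oxo-7-oxabicyclo[4.1.0]heptan-3-yl 3-methylbutanoate | C=C(C(=O)/C=C/C(C)(C)OO)[C@@H]1C[C@@H]2O[C@]2(C)C(=O)[C@H]1OC(=O)CC(C)C | target

**Step count.** Total: 12 steps. Longest linear sequence: 9 steps (steps 1–7, 11, 12); steps 8–10 form the three-step side branch.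

**Steps most likely to fail**

1. Step 11 (key coupling). The O–O bond may be cleaved reductively by low-valent palladium, or the acyl-palladium may lose CO before the vinyl group arrives. The fallback postpones the peroxide and sets out from aldehyde 10. Allylboration with pinacol (2-methylbut-3-en-2-yl)boronate (γ-attack through a chair transition state, toluene, rt) should form the same carbon–carbon bond and give the linear prenyl carbinol, homoallylic alcohol F1 (carbinol configuration irrelevant). Dess–Martin periodinane should oxidise it to the β,γ-unsaturated prenyl ketone F2. A Schenck ene reaction (O2, tetraphenylporphyrin, hν, CH2Cl2, 0 °C) should then remove a hydrogen from the CH2 between ketone and alkene and place the hydroperoxide on the tertiary carbon with an E alkene, coming back to the route at 18 with no protecting group. The regioisomeric secondary hydroperoxide is the expected by-product and would have to be separated.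

2. Step 10 (hydrostannation). Tin hydride or palladium hydride may reduce the peroxide, or tin may be delivered to the internal alkyne carbon. The fallback avoids hydrometalation and sets out from alkyne 14 and aldehyde 10. Zinc acetylide addition (Zn(OTf)2, Et3N, toluene, rt) should give propargylic alcohol F3 (carbinol configuration irrelevant), and a ruthenium-catalysed redox isomerisation of the propargylic alcohol (Trost conditions) should convert it into the (E)-enone, coming back to the route at 17 and by-passing steps 7 and 11.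

3. Step 1 (α'-acyloxylation). Facial selectivity at C6 may be poor, or incomplete carboxylate exchange on manganese may transfer acetate instead of isovalerate. The fallback sets out from carvone 1. Kinetic deprotonation (LDA, THF, −78 °C) and hydroxylation of the C6 enolate with 2-(benzenesulfonyl)-3-phenyloxaziridine, anti to the isopropenyl group, should give trans-hydroxy ketone F4, which isovaleryl chloride (pyridine, DMAP, CH2Cl2, 0 °C) should acylate, coming back to the route at 3.

**Further compounds**

F1 | step 11 | (1S,3S,4S,6S)-4-(3-hydroxy-6-methylhepta-1,5-dien-2-yl)-1-methyl-2-oxo-7-oxabicyclo[4.1.0]heptan-3-yl 3-methylbutanoate | C=C(C(O)CC=C(C)C)[C@@H]1C[C@@H]2O[C@]2(C)C(=O)[C@H]1OC(=O)CC(C)C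
F2 | step 11 | (1S,3S,4S,6S)-1-methyl-4-(6-methyl-3-oxohepta-1,5-dien-2-yl)-2-oxo-7-oxabicyclo[4.1.0]heptan-3-yl 3-methylbutanoate | C=C(C(=O)CC=C(C)C)[C@@H]1C[C@@H]2O[C@]2(C)C(=O)[C@H]1OC(=O)CC(C)C
F3 | step 10 | (1S,3S,4S,6S)-4-{3-hydroxy-6-[(2-methoxypropan-2-yl)peroxy]-6-methylhept-1-en-4-yn-2-yl}-1-methyl-2-oxo-7-oxabicyclo[4.1.0]heptan-3-yl 3-methylbutanoate | C=C(C(O)C#CC(C)(C)OOC(C)(C)OC)[C@@H]1C[C@@H]2O[C@]2(C)C(=O)[C@H]1OC(=O)CC(C)C
F4 | step 1 | (5S,6S)-6-hydroxy-2-methyl-5-(prop-1-en-2-yl)cyclohex-2-en-1-one | C=C(C)[C@@H]1CC=C(C)C(=O)[C@H]1O
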